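- The spring run ends at 0.565 of the ring fraction of the winter run, 26% of the charge against 46%, though both flasks hold protic impurity at 0.10 M.

| flask | starting material | protic impurity | remark | time |
|---|---|---|---|---|
| winter | 0.017 M | 0.10 M | run made earlier |  |
| spring | 0.12 M | 0.10 M | run made earlier |  |
| eta | 0.012 M | 0.100 M |  | 80 min |
| alpha | 0.025 M | 0.100 M |  | 80 min |
| zeta | 0.050 M | 0.100 M |  | 80 min |
| theta | 0.10 M | 0.100 M |  | 80 min |

| run | time / min | ring / % |
|---|---|---|
| winter | 6.00 | 15 |
| winter | 10.0 | 23 |
| winter | 15.0 | 29 |
| winter | 25.0 | 42 |
| winter | 30.0 | 40 |
| winter | 50.0 | 47 |
| winter | 80.0 | 46 |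
| spring | 4.00 | 10 |
| spring | 12.0 | 18 |
| spring | 25.0 | 23 |
| spring | 30.0 | 22 |
| spring | 50.0 | 25 |
| spring | 60.0 | 28 |
| spring | 80.0 | 26 |

(readings scatter by 2 percentage points)

- percent here means starting material units held: one open dimer or side product counts as two
- candidate steps: starting material + ring -> side product; starting material -> ring; starting material + protic impurity -> quenched substrate; 2 starting material -> open dimer
- "hardly changes" means that all values lie within two and a half points (for a concentration: within two and a half percent of the largest)

- amount of ring at the end, in percent of the starting material charged for eta, alpha, zeta, theta, in this order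
- the shape of the row from first to last (rises, then falls / falls all the way / rises all the way / falls, then rises / hardly changes)

- Early on, the two runs make ring alike, 0.0250 min⁻¹ of the charge per minute in winter and 0.0250 min⁻¹ in spring. So, as read, ring closure follows the first power of starting material, and the loss that grows with the charge follows a higher power.
- This note's own reckoning takes the reciprocal of the ring fraction (the selectivity for ring) as a straight line in the charge, through the last reading of each run, with slope 16.2 M⁻¹.
- That line meets zero charge at 52.7% and gives 0.117 M, the charge at which the ring fraction stands at half of that intercept: the halving charge. Both are stretched from two last readings, each with a scatter of 2 percentage points, so they are rough estimates and not readings.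
- At 80 min the flasks should have stopped gaining ring, since the winter run reads 47% at 50.0 min and 46% at 80.0 min.
- The line gives 47.8% for eta, 43.4% for alpha, 36.9% for zeta and 28.4% for theta.
- Leave each charge as written, because the ring fraction moves with it: theta stands at 0.855 of the halving charge.
- The forecast gives 49%, 44%, 38% and 31%, a row that falls all the way, adding: “Impurity depletion is too small to reverse the fall”. At theta it stands higher than this reckoning by 2.6 points.

    starting material + ring → side product (k = 0.00620 M⁻¹ s⁻¹)
    starting material → ring (k = 6.03 × 10⁻⁴ s⁻¹)
    starting material + protic impurity → quenched substrate (k = 0.00551 M⁻¹ s⁻¹)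
    2 starting material → open dimer (k = 0.00701 M⁻¹ s⁻¹)

- The flasks give 47.1%, 42.7%, 36.5% and 28.5%, a row that falls all the way. Open dimer at the end goes from 6.64% of the charge in eta to 34.3% in theta. With the halving charge, the line gave 28.4% for theta, which holds 28.5%. For zeta, at 0.428 of the halving charge, it gave 36.9%, and zeta holds 36.5%.

Readings and results were generated by integration with constants of no real substance, noise included.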